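The strategy rests on cutting together the crowded C7–C5' biaryl bond and the C4'–C4a' bond of the carbocycle (C1'–C4', C4a', C8a') fused to arene B' (calamenene numbering; primed = half joined through C5'). C4a' is meta to O8' and cannot be alkylated directly, whereas C8a' is ortho, so C4' is parked on C8a' in a spiro[4.5]decane. An aryl metal adds to a spiro ene-dione. Acid then dehydrates the carbinol and, in one operation, expands the cyclopentane to the six-membered ring by a 1,2-shift, aromatises B', installs the fourth ortho substituent of the biaryl and unmasks the phenol. Both halves derive from one (+)-menthone-based spiroenone carrying both stereocentres.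

Key step: step 12

Assumption: the given structure defines four carbon stereocentres but not the sense of the C7–C5' axis. The axis is taken as it forms.

Labels: C1 = CHMe, C2, C3, C4 = CH(iPr), C4a, C5–C8 (arene), C8a. In the spiro compounds the same labels are kept. The six-membered ring is C4a–C5–C6–C7–C8–C8a (C8a = spiro carbon) and the cyclopentane is C8a–C1–C2–C3–C4.

Step 1
Reactants: 1 (+)-menthone
Product: 3 (3S,6R)-2-diazo-6-isopropyl-3-methylcyclohexan-1-one, via trifluoroacetyl ketone 2 (not isolated)
Conditions: LiN(SiMe3)2, THF, -78 °C; CF3CO2CH2CF3; aq HCl; then MsN3, Et3N, H2O, MeCN, rt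
Reagents that add atoms: methanesulfonyl azide CS(=O)(=O)N=[N+]=[N-]; 2,2,2-trifluoroethyl trifluoroacetate O=C(OCC(F)(F)F)C(F)(F)F (its acyl group stays in 2 only)
Why: Kinetic enolisation at the unsubstituted CH2 (future C8a), C-trifluoroacetylation and detrifluoroacetylative (Regitz-type) diazo transfer should install the diazo group regioselectively at low basicity, so that neither the CH(iPr) nor the CHMe centre is disturbed.

Step 2
Reactants: 3 diazo ketone
Product: 5 methyl (2R,5S)-2-isopropyl-5-methylcyclopentane-1-carboxylate (C1 epimers), via ketene 4 (not isolated)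
Conditions: hν (medium-pressure Hg lamp, Pyrex), MeOH, rt
Reagents that add atoms: methanol CO
Why: Photochemical Wolff rearrangement of a cyclic s-cis diazo ketone: the CH(iPr) carbon migrates with retention to the diazo carbon, the ring contracts to the trans-2-isopropyl-5-methylcyclopentane, methanol traps ketene 4, and the new ester-bearing centre (future C8a) may be a mixture because it is planarised in step 4.

Step 3
Reactants: 5 ester
Product: 6 (2R,5S)-2-isopropyl-5-methylcyclopentane-1-carbaldehyde (C1 epimers)
Conditions: i-Bu2AlH, CH2Cl2, -78 °C; MeOH, aq Rochelle salt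
Reagents that add atoms: none
Why: Partial ester reduction: the tetrahedral aluminium hemiacetal of this hindered ester should survive at -78 °C and release the aldehyde only on work-up.

Step 4
Reactants: 6 aldehyde; 7 but-3-en-2-one (methyl vinyl ketone)
Product: 10 spiroenone (1R,4S)-1-isopropyl-4-methylspiro[4.5]dec-6-en-8-one (CH2CH2 arm cis to methyl), via enamine 8 (not isolated), via keto aldehyde 9 (not isolated)
Conditions: pyrrolidine, toluene, reflux (Dean–Stark); 7, 0 °C to rt; then AcOH, NaOAc, H2O, reflux
Reagents that add atoms: pyrrolidine C1CCNC1 (in 8 only)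
Why: Stork enamine Michael addition followed by aldol condensation (Robinson-type spiroannulation of an alpha-branched aldehyde): the enone approaches the planar C8a of 8 on the face that carries the small methyl group, anti to isopropyl, which sets the quaternary spiro centre with the new C8a–C4a bond cis to methyl.

Step 5
Reactants: 10 spiroenone
Product: 11 (1R,4S)-1-isopropyl-4,8-dimethylspiro[4.5]dec-6-en-8-ol (carbinol epimers)
Conditions: MeLi, Et2O, -78 to 0 °C; H2O
Reagents that add atoms: methyllithium [Li]C
Why: 1,2-Addition of a hard organolithium to the enone carbonyl brings in the future aryl methyl group (C6–CH3); the carbinol configuration is irrelevant because this centre becomes sp2 in step 6.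

Step 6
Reactants: 11 tertiary allylic alcohol
Product: 12 (1R,4S)-1-isopropyl-4,8-dimethylspiro[4.5]dec-7-en-6-one (C4a cis to methyl and C8=O cis to isopropyl)
Conditions: pyridinium chlorochromate [C5H5NH][CrO3Cl], 4 Å sieves, CH2Cl2, rt
Reagents that add atoms: pyridinium chlorochromate [O-][Cr](=O)(=O)Cl.c1cc[nH+]cc1 (the carbonyl O comes from chromate in the [3,3] shift; the original hydroxyl O leaves on chromium)
Why: Babler–Dauben oxidative transposition: the tertiary allylic chromate ester undergoes a [3,3] shift to C8 and is oxidised there, which moves the oxygen next to the spiro carbon (the future phenol position) without touching a stereocentre.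

Step 7
Reactants: 12 spiroenone
Product: 13 (1R,4S)-1-isopropyl-4,8-dimethylspiro[4.5]deca-7,9-dien-6-one
Conditions: chloranil, t-BuOH, reflux
Reagents that add atoms: none
Why: Quinone dehydrogenation through the extended dienol (hydride abstraction from C4a): the alpha' carbon is quaternary, so only the linearly conjugated 2,4-dienone can form.

Step 8
Reactants: 13 spirodienone
Product: 14 (5R,8S)-5-isopropyl-3,8-dimethyl-5,6,7,8-tetrahydronaphthalen-1-ol [(1S,4R)-8-hydroxycalamenene]
Conditions: CF3CO2H, CH2Cl2, 0 °C to rt
Reagents that add atoms: none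
Why: Dienone–phenol rearrangement: O-protonation makes C4a cationic, C4 shifts from the spiro carbon C8a to C4a with retention for the conformational reason given in step 12, and proton loss gives the arene, so both stereocentres arrive unchanged in the trans-tetralin.

Step 9
Reactants: 14 phenol
Product: 15 methoxymethyl ether of 14
Conditions: NaH, MOMCl, THF/DMF, 0 °C
Reagents that add atoms: chloromethyl methyl ether COCCl
Why: Williamson-type O-alkylation of the phenoxide gives an acetal that protects O8 and will direct the metalation.

Step 10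
Reactants: 12 spiroenone
Product: 16 (1R,4S)-1-isopropyl-4,8-dimethylspiro[4.5]dec-7-ene-6,9-dione
Conditions: Pd(OH)2 on carbon (cat.), t-BuOOH, K2CO3, CH2Cl2, 4 °C to rt
Reagents that add atoms: tert-butyl hydroperoxide CC(C)(C)OO
Why: Radical allylic (gamma) oxidation of an enone to a 1,4-ene-dione: tert-butylperoxyl radicals abstract the weakest C–H, that of the ring C5' methylene, in preference to the primary C6'-methyl hydrogens, and the derived peroxide collapses to the ketone.

Step 11
Reactants: 15 MOM ether; 16 ene-dione
Product: 19 9-aryl-9-hydroxy-spiroenone (carbinol epimers; aryl = C7 of 15), via aryllithium 17 (not isolated), via arylcerium dichloride 18 (not isolated)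
Conditions: 15, n-BuLi, TMEDA, Et2O, 0 °C to rt; anhydrous CeCl3, THF, -78 °C; 16, -78 °C; H2O
Reagents that add atoms: n-butyllithium [Li]CCCC (Li in 17 only); cerium trichloride Cl[Ce](Cl)Cl (Ce and Cl in 18 only)
Why: Directed ortho-metalation can only occur at C7 because the other ortho position (C8a) is substituted, transmetalation to the less basic organocerium suppresses enolisation, and 1,2-addition should take place at the C5' carbonyl because the C8' carbonyl is shielded by the fully substituted spiro carbon; the new carbinol centre is lost in step 12.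

Step 12
Reactants: 19 carbinol
Product: 22 target biaryl diol CNP0145304.1, via aryl dienone 20 (not isolated), via MOM-protected biaryl 21 (not isolated)
Conditions: CF3CO2H/CH2Cl2 (1:3), 0 °C to rt; then MeOH, 40 °C
Reagents that add atoms: none
Why: Acid ionises the tertiary, benzylic and allylic C5'–OH and loss of a C4a' proton gives the linearly conjugated dienone 20; O-protonation of 20 places cationic character on C4a', next to the spiro carbon C8a', C4' undergoes a suprafacial 1,2-shift from C8a' to C4a', loss of the C4a' proton aromatises ring B' (21), and methanolysis of the acetal frees O8 (22). The closest known reaction type is the dienone–phenol rearrangement of 6,6-spiro-fused cyclohexa-2,4-dienones (spiro[4.5]decadienone to 5,6,7,8-tetrahydro-1-naphthol). No ring is closed by cyclisation: the six-membered carbocycle arises by ring expansion, C4a' being inserted into the C8a'–C4' bond of the cyclopentane. No new carbon stereocentre is made: C4' migrates with retention, C1' is untouched, the spiro centre is erased, and only the biaryl axis is new. The step needs C4' and not C1' to migrate, and the spiro configuration from step 4 should secure this: with C4a' cis to the methyl and C8' cis to the isopropyl group, the C4' shift leads to an arenium ion with both alkyl groups pseudoaxial, whereas a C1' shift would press isopropyl against O8' and methyl against the aryl group in the ring plane. Aromatisation makes the sequence irreversible and spares any cross-coupling at the position flanked by the C6' methyl and the isopropyl-bearing C4'.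

Compound list
1 | (+)-menthone, (2R,5S)-2-isopropyl-5-methylcyclohexan-1-one | C1C(=O)[C@@H](C(C)C)CC[C@@H]1C | starting material
2 | (3S,6R)-6-isopropyl-3-methyl-2-(trifluoroacetyl)cyclohexan-1-one (enolised 1,3-dicarbonyl) | O=C(C1C(=O)[C@@H](C(C)C)CC[C@@H]1C)C(F)(F)F | intermediate
3 | (3S,6R)-2-diazo-6-isopropyl-3-methylcyclohexan-1-one | [N-]=[N+]=C1C(=O)[C@@H](C(C)C)CC[C@@H]1C | intermediate
4 | [(2R,5S)-2-isopropyl-5-methylcyclopentylidene]ketene | O=C=C1[C@@H](C(C)C)CC[C@@H]1C | intermediate
5 | methyl (2R,5S)-2-isopropyl-5-methylcyclopentane-1-carboxylate, methyl and isopropyl trans, C1 epimers | COC(=O)C1[C@@H](C(C)C)CC[C@@H]1C | intermediate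
6 | (2R,5S)-2-isopropyl-5-methylcyclopentane-1-carbaldehyde, C1 epimers | O=CC1[C@@H](C(C)C)CC[C@@H]1C | intermediate
7 | but-3-en-2-one | CC(=O)C=C | starting material
8 | 1-{[(2R,5S)-2-isopropyl-5-methylcyclopentylidene]methyl}pyrrolidine | C(=C1[C@@H](C(C)C)CC[C@@H]1C)N1CCCC1 | intermediate
9 | (2R,5S)-2-isopropyl-5-methyl-1-(3-oxobutyl)cyclopentane-1-carbaldehyde, oxobutyl arm cis to methyl | CC(=O)CC[C@]1(C=O)[C@@H](C(C)C)CC[C@@H]1C | intermediate
10 | (1R,4S)-1-isopropyl-4-methylspiro[4.5]dec-6-en-8-one, CH2CH2 arm cis to methyl, vinyl arm cis to isopropyl | O=C1C=C[C@@]2(CC1)[C@@H](C(C)C)CC[C@@H]2C | intermediate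
11 | (1R,4S)-1-isopropyl-4,8-dimethylspiro[4.5]dec-6-en-8-ol, carbinol epimers | CC1(O)C=C[C@@]2(CC1)[C@@H](C(C)C)CC[C@@H]2C | intermediate
12 | (1R,4S)-1-isopropyl-4,8-dimethylspiro[4.5]dec-7-en-6-one, carbonyl cis to isopropyl | CC1=CC(=O)[C@@]2(CC1)[C@@H](C(C)C)CC[C@@H]2C | intermediate
13 | (1R,4S)-1-isopropyl-4,8-dimethylspiro[4.5]deca-7,9-dien-6-one | CC1=CC(=O)[C@@]2(C=C1)[C@@H](C(C)C)CC[C@@H]2C | intermediate
14 | (5R,8S)-5-isopropyl-3,8-dimethyl-5,6,7,8-tetrahydronaphthalen-1-ol | Cc1cc2c(c(O)c1)[C@@H](C)CC[C@@H]2C(C)C | intermediate
15 | methoxymethyl ether of 14 | Cc1cc2c(c(OCOC)c1)[C@@H](C)CC[C@@H]2C(C)C | intermediate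
16 | (1R,4S)-1-isopropyl-4,8-dimethylspiro[4.5]dec-7-ene-6,9-dione | CC1=CC(=O)[C@@]2(CC1=O)[C@@H](C(C)C)CC[C@@H]2C | intermediate
17 | C7-lithio derivative of 15 | Cc1cc2c(c(OCOC)c1[Li])[C@@H](C)CC[C@@H]2C(C)C | intermediate
18 | C7-dichlorocerio derivative of 15 | Cc1cc2c(c(OCOC)c1[Ce](Cl)Cl)[C@@H](C)CC[C@@H]2C(C)C | intermediate
19 | 9-hydroxy-9-aryl-(1R,4S)-1-isopropyl-4,8-dimethylspiro[4.5]dec-7-en-6-one, aryl = C7 of 15, carbinol epimers | CC1=CC(=O)[C@@]2(CC1(O)c3c(C)cc4c(c3OCOC)[C@@H](C)CC[C@@H]4C(C)C)[C@@H](C(C)C)CC[C@@H]2C | intermediate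
20 | 9-aryl-(1R,4S)-1-isopropyl-4,8-dimethylspiro[4.5]deca-7,9-dien-6-one | CC1=CC(=O)[C@@]2(C=C1c3c(C)cc4c(c3OCOC)[C@@H](C)CC[C@@H]4C(C)C)[C@@H](C(C)C)CC[C@@H]2C | intermediate
21 | 7,5'-linked bis(8-hydroxycalamenene), O8 as MOM ether, O8' free | Cc1cc2c(c(OCOC)c1-c1c(C)cc(O)c3c1[C@@H](C(C)C)CC[C@@H]3C)[C@@H](C)CC[C@@H]2C(C)C | intermediate
22 | CNP0145304.1, 7,5'-linked dimer of (1S,4R)-8-hydroxycalamenene | Cc1cc2c(c(O)c1-c1c(C)cc(O)c3c1[C@@H](C(C)C)CC[C@@H]3C)[C@@H](C)CC[C@@H]2C(C)C | target

Total step count: 12. Longest linear sequence: 11 (steps 1–9, 11, 12; step 10 branches from 12).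

Steps most likely to fail

Step 12. The methyl-bearing carbon may migrate in place of the isopropyl-bearing one. The cation may also be intercepted by the neighbouring oxygen before the shift. Crowding by the aryl group next to the migration terminus would favour both. The fallback sets out from 15 and 17 and comes back at 22. It leaves the ring expansion at the monomer stage (step 8, where no aryl group flanks the terminus) and makes the biaryl bond by cross-coupling.
- Bromination of 15 with NBS in MeCN, para to the acetal oxygen, should give the 5-bromide F1.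
- Treating 17 with ZnCl2 should give the arylzinc chloride F2.
- Negishi coupling under zerovalent palladium (Pd2(dba)3, RuPhos, THF, 70 °C) should give the bis-MOM biaryl F3.
- HCl in MeOH should then give 22.

Step 11. The hindered aryl metal may enolise the ene-dione or reduce it by single-electron transfer instead of adding to the carbonyl. The fallback sets out from 16 and 17 and comes back at 20.
- KN(SiMe3)2 and PhNTf2 (THF, -78 °C) should convert 16 through its C4a' enolate into the dienone triflate F4.
- Treating 17 with 2-isopropoxy-4,4,5,5-tetramethyl-1,3,2-dioxaborolane should give the boronic ester F5.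
- Suzuki–Miyaura coupling (Pd(OAc)2, SPhos, K3PO4, toluene/H2O) at this still only tri-ortho-flanked vinyl position should give 20. It is isolated this time and submitted to the acid conditions of step 12.

Step 4. Bond formation at the carbon flanked by two branched centres may be slow, and the facial selectivity may be poor. That would erode the spiro configuration on which steps 8 and 12 depend. The fallback sets out from 5 and comes back at 9.
- The ester enolate (LiN(iPr)2, THF/DMPU, -78 °C) is alkylated anti to isopropyl with 2-(2-iodoethyl)-2-methyl-1,3-dioxolane to give the quaternary ester F6.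
- i-Bu2AlH should give the ketal aldehyde F7.
- Aqueous HCl should release 9, and KOH in MeOH closes it to 10.

Further compounds
F1 | step 12 | 5-bromo derivative of 15 (bromine para to OMOM) | Cc1cc(OCOC)c2c(c1Br)[C@@H](C(C)C)CC[C@@H]2C
F2 | step 12 | C7-chlorozincio derivative of 15 | Cc1cc2c(c(OCOC)c1[Zn]Cl)[C@@H](C)CC[C@@H]2C(C)C
F3 | step 12 | bis-MOM ether of 22 | Cc1cc2c(c(OCOC)c1-c1c(C)cc(OCOC)c3c1[C@@H](C(C)C)CC[C@@H]3C)[C@@H](C)CC[C@@H]2C(C)C
F4 | step 11 | (1R,4S)-1-isopropyl-4,8-dimethyl-6-oxospiro[4.5]deca-7,9-dien-9-yl trifluoromethanesulfonate | CC1=CC(=O)[C@@]2(C=C1OS(=O)(=O)C(F)(F)F)[C@@H](C(C)C)CC[C@@H]2C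
F5 | step 11 | C7-pinacolboronate of 15 | Cc1cc2c(c(OCOC)c1B3OC(C)(C)C(C)(C)O3)[C@@H](C)CC[C@@H]2C(C)C
F6 | step 4 | methyl (2R,5S)-2-isopropyl-5-methyl-1-[2-(2-methyl-1,3-dioxolan-2-yl)ethyl]cyclopentane-1-carboxylate, new arm cis to methyl | COC(=O)[C@@]1(CCC2(C)OCCO2)[C@@H](C(C)C)CC[C@@H]1C
F7 | step 4 | corresponding carbaldehyde | O=C[C@@]1(CCC2(C)OCCO2)[C@@H](C(C)C)CC[C@@H]1C
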